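The target is what I want from these flasks, but it forms from the starting material while other steps consume the same starting material, and a reversible step then bleeds the target into its isomer.

| flask | starting material | protic impurity | temperature | time |
|---|---|---|---|---|
| Thursday's | 0.050 M | 0.0500 M | 0 °C | 8.0 d |
| Sunday's | 0.050 M | 0.0500 M | 50 °C | 8.0 d |
| Tuesday's | 0.050 M | 0.0500 M | −25 °C | 8.0 d |
| Saturday's | 0.050 M | 0.0500 M | 25 °C | 8.0 d |

    starting material → side product (k1 = 2.19 × 10⁻⁵ min⁻¹, Ea1 = 115 kJ mol⁻¹)
    target ⇌ isomer of the product (K2 = 2.0, k2 = 4.33 × 10⁻⁴ min⁻¹, Ea2 = 113 kJ mol⁻¹, ΔH2 = −27.0 kJ mol⁻¹)
    starting material → target (k3 = 0.00171 min⁻¹, Ea3 = 99.0 kJ mol⁻¹)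
    2 starting material → homo dimer (k4 = 0.00519 L mol⁻¹ min⁻¹, Ea4 = 92.0 kJ mol⁻¹)
    starting material + protic impurity → quenched substrate (k5 = 0.00390 L mol⁻¹ min⁻¹, Ea5 = 93.0 kJ mol⁻¹)
    (constants at 50 °C)

- in percentages every species weighs as the starting material in it: one homo dimer counts as two
- two of one species on the left: rate k times its square, two consumed each time
- the list of constants is for 50 °C, to be carried to other temperatures by the activation energies and enthalpies

1. the flask that comes out highest in amount of target, in percent of the starting material charged, or "all alike" when all lie within 1.5 percentage points (Thursday's / Sunday's / Tuesday's / Saturday's / all alike)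
2. target at the end, in percent of the starting material charged, Thursday's
3. target at the end, in percent of the starting material charged, Sunday's
4. target at the end, in percent of the starting material charged, Tuesday's
5. target at the end, in percent of the starting material charged, Saturday's

I divide the rate at which target forms by the rate at which starting material falls, so that time drops out. I hold the protic impurity at its charge, which makes its step pseudo-first-order. Summing over the whole charge gives the share, the part of the spent starting material that becomes target: the constant to target, divided by the dimer's rate constant at the charge, times the natural log of one plus that dimer constant over the sum of the first-order losses. For Sunday's flask the dimer constant is 5.19 × 10⁻⁴ min⁻¹ and the first-order sum 0.00193 min⁻¹, so the share is 78.6%.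

In Sunday's flask the starting material has a first life of 0.284 d and target relaxes towards its isomer with a life of 1.07 d. The run is longer than both, so by my reckoning the curve climbs within a day, turns over and lies at the share divided by one plus the equilibrium constant: 26.2%.

In Saturday's flask the curve starts with a slope of 0.112 d⁻¹ of the charge. The first-order losses are 0.128 d⁻¹ and the dimer constant 0.0423 d⁻¹, so the knee comes near 5.86 d. Saturday's share, reckoned for the whole charge spent, is 75.5%, and the target formed by 8.0 d comes by the same reckoning to 50.8% of the charge. The isomer step, at 0.0183 d⁻¹, acts on about half of that over the run, which leaves 47.1%. Saturday's level, with an equilibrium constant of 4.64, lies far off at 13.4%.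

In the cold flasks the slope simply runs on, which gives 2.32% for Thursday's and 0.0287% for Tuesday's. I commit to Saturday's as highest.

The forecast gives 2.27% for Thursday's, 26.3% for Sunday's, 0.029% for Tuesday's and 46.7% for Saturday's, and names Saturday's, on the ground that “only a little isomerises, so Saturday's comes out highest”.

The simulation gives 2.27% for Thursday's, 26.3% for Sunday's, 0.0287% for Tuesday's and 46.7% for Saturday's, so Saturday's stands highest.

Sunday's target ends low mainly because of the passing of target into its isomer: with that step struck out, Sunday's target ends at 78.9% instead of 26.3%, close to the share of 78.6% reckoned with the protic impurity held at its charge. Saturday's flask, left until 80.0 d, has 0% of its starting material, and its target and isomer together hold 75.9% against a share of 75.5%, with target itself down to 26.0%.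

The rate constants are invented; what happens was integrated by code.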